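**Plan**

1. Germacrane numbering is used (ring C1–C10, C14 on C10, C15 on C4, lactone carbons C11–C13). The ester carbon C14 on C10 lies across the ring from C5, and the oxirane oxygen on C1 is 1,4 to the methyl-bearing C4. Hence C5–C10 plus C14 is a tropone, and C1–C4 plus that oxygen is 2-methylfuran.
2. Cuts, last bond first: C8–O(acyl) (Mitsunobu); lactone carbonyl C12 (cyclocarbonylation of a C7 ethynyl group); C7–C11 (alkynyl opening of a C7–C8 epoxide); C10–O of the oxirane (enolate iodination and closure); C4=C5 back to C14–C5 and C4–O (retro-Claisen/E1cB read backwards); finally C1–C10 and C4–C5 ([6+4]).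
3. Forward: step 1 closes the ten-membered carbocycle as the rim of a doubly bridged cage. The cage is oxygenated on its open face, methoxide then cuts the carbonyl bridge and the ether bridge to free the monocyclic germacrene, and oxirane, lactone and ester follow.
4. Stereochemistry: the absolute sense and C1 come from the chiral Lewis acid of step 1. O6, O9 and the C7–C8 epoxide come from the cage face syn to the carbonyl bridge. C7 and C8 are set by two SN2 inversions, C6 by hydride anti to the epoxide, C10 by a chelated enolate. A lipase tells C9–OH from C6–OH, which the remote methyl group cannot do.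

Key step: step 1

Which hand of the prolinol-derived catalyst of step 1 gives the enantiomer drawn for 3 is not assigned in advance; both are equally available.

Remark on the ring opening: in the exo cage the C14–C5 and C4–O bonds are gauche (chair tetrahydropyranone), so a concerted Grob fragmentation is not expected. The opening is therefore run stepwise, as a retro-Claisen cleavage of a C14/C6 1,3-diketone followed by E1cB loss of the C4 oxygen. This is why C6 is taken to the ketone (step 6) and reduced again (step 8).

**Route**

Step 1
Reactants: 1 tropone; 2 2-methylfuran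
Product: 3 exo [6+4] cage trienone (C14 ketone bridging C10/C5; oxygen bridging C1/C4 anti to it; methyl on C4; C6=C7–C8=C9 diene; C2=C3 alkene)
Conditions: 2 (5 equiv), B-(o-tolyl)oxazaborolidinium triflimide (from α,α-diphenylprolinol, activated with HNTf2; 20 mol %, enantiomer giving 3), CH2Cl2, −78 → −40 °C
Reagents that add atoms: none
Why: Proposed new method: the cationic boron Lewis acid binds the tropone oxygen and makes the 6π system a hydroxytropylium-like electrophile whose α-carbons add suprafacially across C5/C2 of the furan (allowed [π6s+π4s], probably asynchronous: C1–C10 forms first and the methyl-stabilised oxocarbenium at C4 then collapses onto the boron dienolate at C5). The closest known reactions are the thermal exo-selective [6+4] additions of tropone to cyclopentadiene and the [4+3] additions of furans to oxyallyl cations, whose compact transition state corresponds to the exo mode here; furan as the 4π partner of tropone and catalytic enantiocontrol are unproven. The ten-membered carbocycle arises as the periphery of the adduct in a bimolecular cycloaddition, and in the same event the tetrahydropyranone ring C14–C10–C1–O–C4–C5 closes as a chair, so no end-to-end medium-ring closure is needed. The stereocentres C1, C4, C5 and C10 follow relatively from suprafacial addition on both partners and the exo approach (ether bridge anti to carbonyl bridge), and absolutely from the catalyst, which covers one face of the bound tropone. The step needs periselectivity over [4+2] addition and over Friedel–Crafts substitution (proton loss from C1 of the zwitterion), which low temperature, the non-basic counter-ion and the cation-stabilising methyl group should favour; regiochemistry is no issue because the two α-carbons of tropone are equivalent.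

Step 2
Reactants: 3 cage trienone
Product: 5 cage enediol (6,9-cis-diol on the carbonyl-bridge face; C7=C8), via endoperoxide 4 (not isolated)
Conditions: O2, visible light, tetraphenylporphyrin (cat.), CH2Cl2, −30 °C; then Zn, AcOH, 0 °C
Reagents that add atoms: oxygen, O=O
Why: [4+2] photooxygenation puts singlet oxygen across C6/C9 of the cisoid diene from the open face syn to the carbonyl bridge (the other face lies under the ether oxygen), which sets both oxygens cis, and zinc in acetic acid then cleaves only the O–O bond.

Step 3
Reactants: 5 cage enediol
Product: 6 cage epoxy diol (C7–C8 epoxide cis to both hydroxyls)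
Conditions: VO(acac)2 (5 mol %), t-BuOOH, CH2Cl2, 0 °C
Reagents that add atoms: tert-butyl hydroperoxide, CC(C)(C)OO
Why: In this hydroxyl-directed (vanadyl-catalysed) epoxidation both allylic alcohols deliver the oxidant to the face they occupy, which is also the convex face, so the epoxide forms cis to O6 and O9, while the C2=C3 alkene, which has no free allylic hydroxyl, is left alone.

Step 4
Reactants: 6 cage epoxy diol
Product: 7 2,3-dihydro epoxy diol
Conditions: H2 (1 atm), Pd/C, EtOAc, rt
Reagents that add atoms: none
Why: Heterogeneous hydrogenation reduces the strained cis-disubstituted C2=C3 alkene, the only alkene left, and a non-allylic epoxide is not hydrogenolysed under neutral conditions.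

Step 5
Reactants: 7 2,3-dihydro epoxy diol
Product: 8 9-O-acetate of 7
Conditions: Burkholderia cepacia lipase, vinyl acetate, t-BuOMe, 30 °C
Reagents that add atoms: vinyl acetate, C=COC(C)=O
Why: In this lipase-catalysed acyl transfer the C6 and C9 carbinols are alike in constitution but opposite in local configuration, and by the Kazlauskas rule (hydroxyl toward the viewer, large cage carbon C10 on the right, epoxide carbon C8 on the left) the enzyme should acylate C9–OH only, which breaks the pseudo-symmetry of the cage.

Step 6
Reactants: 8 9-O-acetate
Product: 9 C6 ketone of 8 (cage 1,3-diketone C14/C6)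
Conditions: Dess–Martin periodinane, pyridine, CH2Cl2, 0 °C → rt
Reagents that add atoms: none
Why: Dess–Martin oxidation of the one free secondary alcohol removes H6 intramolecularly within the periodinane ester, so the crowding of that hydrogen by the C4 methyl group does not matter, and no stereocentre is touched.

Step 7
Reactants: 9 cage 1,3-diketone
Product: 11 (4Z)-germacrene enone (C10 methyl ester; 1-OH; 9-OH; 7,8-epoxide; C6 ketone), via bridged keto ester 10 (not isolated)
Conditions: NaOMe (0.5 equiv), MeOH, 0 °C → rt; AcOH quench
Reagents that add atoms: methanol (as NaOMe/MeOH), CO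
Why: In this retro-Claisen/E1cB cascade methoxide removes the acetate and adds to the bridging C14 ketone, the C14–C5 bond breaks because only C5 can leave as an enolate (of the C6 ketone), and that enolate expels the C4 ether oxygen to give the C4=C5 enone, the C10 methyl ester and the C1 alcohol with C1 and C10 unchanged; the Z alkene (C3 cis to C6) is the stable geometry of a cyclodecenone and is reached through reversible conjugate addition of methoxide, and C7, being an epoxide carbon, can neither enolise nor eliminate.

Step 8
Reactants: 11 germacrene enone
Product: 12 1,6,9-triol (C6–OH cis to the epoxide oxygen)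
Conditions: NaBH4, CeCl3·7H2O, MeOH, −40 °C
Reagents that add atoms: none
Why: Luche reduction delivers hydride 1,2 to the cross-conjugated ketone from the face opposite the adjacent epoxide oxygen, which gives the C6 alcohol cis to the epoxide as the target requires and avoids conjugate reduction.

Step 9
Reactants: 12 1,6,9-triol
Product: 15 6-O-TBS ether of 12, via phenylboronate 13 (not isolated), via silylated phenylboronate 14 (not isolated)
Conditions: PhB(OH)2, 4 Å molecular sieves, CH2Cl2, rt; TBSOTf, 2,6-lutidine, −78 °C; pinacol, rt
Reagents that add atoms: tert-butyldimethylsilyl triflate, CC(C)(C)[Si](C)(C)OS(=O)(=O)C(F)(F)F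
Why: Transient boronate protection ties the C1/C9 1,3-diol as a six-membered phenylboronate, so that only the allylic C6 hydroxyl is silylated, and transesterification with pinacol then frees the diol; no stereocentre is affected.

Step 10
Reactants: 15 6-O-TBS diol
Product: 16 7-[(trimethylsilyl)ethynyl] 1,8,9-triol (alkynyl trans to O6 and O8)
Conditions: Me3SiC≡CH, n-BuLi, then Et2AlCl, toluene, 0 °C; add 15, 0 °C → rt
Reagents that add atoms: trimethylsilylacetylene (as its diethylaluminium acetylide), C#C[Si](C)(C)C
Why: In this hydroxyl-directed epoxide opening by an alkynylalane (Oshima–Nozaki type) the C9 aluminium alkoxide chelates the cis epoxide oxygen and the alkynyl group attacks the distal carbon C7 with inversion, which places the two-carbon unit on the face opposite O6 and leaves C8–OH cis to C9–OH.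

Step 11
Reactants: 16 alkynyl triol
Product: 17 8,9-O-isopropylidene derivative (C1–OH free)
Conditions: 2,2-dimethoxypropane, PPTS (cat.), CH2Cl2, rt
Reagents that add atoms: 2,2-dimethoxypropane, COC(C)(C)OC
Why: Acid-catalysed acetonide formation selects the cis-vicinal C8/C9 diol (five-membered dioxolane) over the C1/C9 1,3-diol, which masks O9 for the next step and O8 for the lactone closure.

Step 12
Reactants: 17 acetonide
Product: 19 1,10-epoxide (glycidic methyl ester), via iodo ester 18 (not isolated)
Conditions: LiN(i-Pr)2 (2.5 equiv), THF, −78 → −40 °C; I2, −78 °C → rt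
Reagents that add atoms: none
Why: In this β-hydroxy ester dianion iodination with Darzens-type closure the C1 lithium alkoxide chelates the C10 ester enolate, iodine enters on the chelate face anti to C2, and on warming the alkoxide displaces iodide with inversion, which gives the ring-cis oxirane with C14 cis to H1.

Step 13
Reactants: 19 glycidic ester
Product: 20 6-hydroxy 7-ethynyl compound
Conditions: Bu4NF, AcOH, THF, 0 °C → rt
Reagents that add atoms: none
Why: Fluoride-mediated desilylation removes the C6 silyl ether and the alkynylsilane together, and the acetic acid buffer protects the glycidic ester.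

Step 14
Reactants: 20 6-hydroxy 7-ethynyl compound
Product: 21 α-methylene lactone acetonide (6,12-olide, trans-fused)
Conditions: PdCl2(PPh3)2 (5 mol %), SnCl2 (5 mol %), CO (7 atm), MeCN, 65 °C
Reagents that add atoms: carbon monoxide, [C-]#[O+]
Why: In this palladium-catalysed cyclocarbonylation of a homopropargylic alcohol (Norton lactone synthesis) the alkoxycarbonylpalladium unit formed at O6 adds cis across the alkyne and protonolysis gives the α-methylene-γ-lactone, trans-fused because C6–O and C7–C were set trans in steps 8 and 10, while O8 is masked.

Step 15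
Reactants: 21 lactone acetonide
Product: 22 8,9-cis-diol lactone
Conditions: AcOH/H2O (4:1), 40 °C
Reagents that add atoms: none
Why: Acid hydrolysis of the acetonide frees the cis-diol, while the glycidic ester, deactivated toward acid by its carbonyl group, and the lactone survive.

Step 16
Reactants: 22 diol lactone; 23 (S)-2-methylbutanoic acid
Product: 24 target (CNP0581690.1)
Conditions: PPh3, DIAD, toluene, 0 °C → rt
Reagents that add atoms: none
Why: In this Mitsunobu esterification of a vicinal diol the dioxaphosphorane is opened by the carboxylate at C8, the carbon not flanked by the fully substituted C10, with inversion, which gives the C8 ester cis to C7–C11 and leaves C9–OH free; the α-centre of the acid is not enolised under these neutral conditions.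

**Compound list**

1 | tropone (cyclohepta-2,4,6-trien-1-one) | O=C1C=CC=CC=C1 | starting material
2 | 2-methylfuran | Cc1ccco1 | starting material
3 | exo [6+4] cage trienone (C14 ketone across C10/C5, oxygen across C1/C4 anti to it, methyl on C4) | O=C1[C@@H]2C=CC=C[C@H]1[C@]3(C)C=C[C@H]2O3 | intermediate
4 | C6,C9-endoperoxide of 3 (peroxide on the carbonyl-bridge face) | O=C1[C@@H]2[C@H]3C=C[C@H](OO3)[C@H]1[C@]4(C)C=C[C@H]2O4 | intermediate (not isolated)
5 | cage enediol (6,9-cis-diol, C7=C8) | O=C1[C@@H]2[C@H](O)C=C[C@H](O)[C@H]1[C@]3(C)C=C[C@H]2O3 | intermediate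
6 | cage epoxy diol (7,8-epoxide cis to both hydroxyls) | O=C1[C@@H]2[C@H](O)[C@@H]3O[C@@H]3[C@H](O)[C@H]1[C@]4(C)C=C[C@H]2O4 | intermediate
7 | 2,3-dihydro epoxy diol | O=C1[C@@H]2[C@H](O)[C@@H]3O[C@@H]3[C@H](O)[C@H]1[C@]4(C)CC[C@H]2O4 | intermediate
8 | 9-O-acetate of 7 | O=C1[C@@H]2[C@H](OC(C)=O)[C@@H]3O[C@@H]3[C@H](O)[C@H]1[C@]4(C)CC[C@H]2O4 | intermediate
9 | C6 ketone of 8 (cage 1,3-diketone) | O=C1[C@@H]2[C@H](OC(C)=O)[C@@H]3O[C@@H]3C(=O)[C@H]1[C@]4(C)CC[C@H]2O4 | intermediate
10 | 1,4-ether-bridged cyclodecanone methyl ester (C14–C5 cleaved, 9-OH free) | O=C1C[C@]2(C)CC[C@@H](O2)[C@H](C(=O)OC)[C@H](O)[C@@H]3O[C@H]13 | intermediate (not isolated)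
11 | (4Z)-germacrene enone (C10 methyl ester, 1-OH, 9-OH, 7,8-epoxide, C6 ketone) | O=C1/C=C(/C)CC[C@@H](O)[C@H](C(=O)OC)[C@H](O)[C@@H]2O[C@H]12 | intermediate
12 | 1,6,9-triol | O[C@@H]1/C=C(/C)CC[C@@H](O)[C@H](C(=O)OC)[C@H](O)[C@@H]2O[C@H]12 | intermediate
13 | 1,9-O-phenylboronate of 12 | O[C@@H]1/C=C(/C)CC[C@@H](O3)[C@H](C(=O)OC)[C@H](OB3c4ccccc4)[C@@H]2O[C@H]12 | intermediate (not isolated)
14 | 6-O-TBS ether of 13 | CC(C)(C)[Si](C)(C)O[C@@H]1/C=C(/C)CC[C@@H](O3)[C@H](C(=O)OC)[C@H](OB3c4ccccc4)[C@@H]2O[C@H]12 | intermediate (not isolated)
15 | 6-O-TBS ether of 12 (1,9-diol) | CC(C)(C)[Si](C)(C)O[C@@H]1/C=C(/C)CC[C@@H](O)[C@H](C(=O)OC)[C@H](O)[C@@H]2O[C@H]12 | intermediate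
16 | 7-[(trimethylsilyl)ethynyl] 1,8,9-triol | CC(C)(C)[Si](C)(C)O[C@@H]1/C=C(/C)CC[C@@H](O)[C@H](C(=O)OC)[C@H](O)[C@H](O)[C@H]1C#C[Si](C)(C)C | intermediate
17 | 8,9-O-isopropylidene derivative of 16 | CC(C)(C)[Si](C)(C)O[C@@H]1/C=C(/C)CC[C@@H](O)[C@H](C(=O)OC)[C@@H]2OC(C)(C)O[C@@H]2[C@H]1C#C[Si](C)(C)C | intermediate
18 | C10 iodide of 17 (iodine anti to C2) | CC(C)(C)[Si](C)(C)O[C@@H]1/C=C(/C)CC[C@@H](O)[C@@](I)(C(=O)OC)[C@@H]2OC(C)(C)O[C@@H]2[C@H]1C#C[Si](C)(C)C | intermediate (not isolated)
19 | 1,10-epoxide (glycidic methyl ester) | CC(C)(C)[Si](C)(C)O[C@@H]1/C=C(/C)CC[C@H]3O[C@@]3(C(=O)OC)[C@@H]2OC(C)(C)O[C@@H]2[C@H]1C#C[Si](C)(C)C | intermediate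
20 | 6-hydroxy 7-ethynyl epoxy ester | O[C@@H]1/C=C(/C)CC[C@H]3O[C@@]3(C(=O)OC)[C@@H]2OC(C)(C)O[C@@H]2[C@H]1C#C | intermediate
21 | α-methylene 6,12-lactone, 8,9-acetonide | C=C1C(=O)O[C@@H]2/C=C(/C)CC[C@H]3O[C@@]3(C(=O)OC)[C@@H]4OC(C)(C)O[C@@H]4[C@@H]12 | intermediate
22 | α-methylene 6,12-lactone, 8,9-cis-diol (C8 epimeric to the target) | C=C1C(=O)O[C@@H]2/C=C(/C)CC[C@H]3O[C@@]3(C(=O)OC)[C@H](O)[C@H](O)[C@@H]12 | intermediate
23 | (S)-2-methylbutanoic acid | CC[C@H](C)C(=O)O | starting material
24 | CNP0581690.1 (methyl 1,10-epoxy-9-hydroxy-8-[(S)-2-methylbutanoyloxy]-(4Z)-germacra-4,11(13)-dien-6,12-olid-14-oate) | C=C1C(=O)O[C@@H]2/C=C(/C)CC[C@H]3O[C@@]3(C(=O)OC)[C@H](O)[C@@H](OC(=O)[C@@H](C)CC)[C@@H]12 | target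

**Count**

Total steps: 16. Longest linear sequence: 16 steps (1 and 2 to 24).

**Steps most likely to fail**

Step 1 (proposed new method). The activated tropone may be attacked only once by the furan, after which the zwitterion loses a proton (Friedel–Crafts substitution) or closes in a [4+2] sense, and the furan may oligomerise under the acid. The fallback uses the known [4+3] cycloaddition of furans with cyclic oxyallyl cations; it sets out from 2 and comes back at 3, as the racemate. Commercial cyclohept-4-en-1-one is α-chlorinated (LiN(i-Pr)2, Me3SiCl, then N-chlorosuccinimide) to 2-chlorocyclohept-4-en-1-one F1. Generation of the oxyallyl cation (NaOCH2CF3, CF3CH2OH) in the presence of 2 should give, through the compact transition state, the cage enone F2, which has the ring fusion of 3 but only the C7=C8 alkene. Allylic bromination (N-bromosuccinimide, AIBN) gives the bromide F3, whose allylic isomers converge, and DBU removes HBr to give racemic 3. The enantiomers are parted at step 5: the lipase should acetylate C9–OH in the enantiomer of the main route and C6–OH in its antipode, which gives separable constitutional isomers.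

Step 7. The cascade may stop after the C–C cleavage at the bridged keto ester, the released C1 alkoxide may add back across the ring to the enone, or the E alkene may form. The fallback separates the two events; it sets out from 9 and comes back at 11. Catalytic K2CO3 in MeOH at −20 °C is expected to stop at 10, which is then isolated. DBU with Me3SiCl in CH2Cl2 effects the E1cB opening while silylating the released C1 oxygen (and O9) at once, so that re-addition cannot occur, giving the 1,9-bis(trimethylsilyl) ether F4. A wrong alkene geometry would be equilibrated at this stage by iodine under visible light, and aqueous citric acid then returns 11.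

Step 12. Deprotonation of the tertiary C10–H may be slow, the enolate may expel the C9 acetal oxygen, or iodine may enter on the wrong face.

**Further compounds**

F1 | step 1 | 2-chlorocyclohept-4-en-1-one (racemic) | O=C1CCC=CCC1Cl
F2 | step 1 | cage enone with C7=C8 alkene only (racemic, relative configuration of 3) | O=C1[C@@H]2CC=CC[C@H]1[C@]3(C)C=C[C@H]2O3
F3 | step 1 | C9 allylic bromide of F2 (racemic, bromine configuration not controlled) | O=C1[C@@H]2C(Br)C=CC[C@H]1[C@]3(C)C=C[C@H]2O3
F4 | step 7 | 1,9-bis(trimethylsilyl) ether of 11 | O=C1/C=C(/C)CC[C@@H](O[Si](C)(C)C)[C@H](C(=O)OC)[C@H](O[Si](C)(C)C)[C@@H]2O[C@H]12
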